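**Strategy.** The oxolane ring is opened at C4–C5, the bond joining the tertiary carbinol carbon to the ring OCH2 carbon. C5 is an α-alkoxymethyl carbon and C4 (C–OH plus benzyl) is a masked arylalkyne carbon, so the ring can be closed by an alkoxymethyl radical. The precursor is an open-chain syn homopropargylic alcohol carrying OCH2CO2H on the benzylic oxygen. Photoreductive decarboxylation of its N-acyloxyphthalimide gives the O–CH2 radical, which cyclises 5-exo-dig onto the arylalkyne to a 4-benzylidene oxolane. Because the C2 aryl and C3 CH2OBn groups are cis, epoxidation from the open face and hydrogenolysis then deliver C4 with OH trans and benzyl cis.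

Key step: step 15

Remark 1: The target is taken exactly as drawn. Oxolane labels used here: O1, C2 (dihydrobenzofuranyl, R), C3 (CH2OH, R), C4 (carbinol with benzyl, S), C5 (CH2); the C2 aryl, C3 CH2OH and C4 benzyl groups are all cis, the C4 OH is trans to them, and the 2,3-dihydrobenzofuran is cis-(2R,3R).
Remark 2: The sense of induction of the chiral catalysts in steps 4 and 10 is assigned by analogy with close precedent; if an assignment proves opposite, the antipodal catalyst is used.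
Remark 3: The alkene geometry of 21 and the configuration of the benzylic epoxide carbon of 22 are left open because step 17 erases both.
Remark 4: Abbreviations: Ar = 4-(benzyloxy)-3-methoxyphenyl; DHB = (2R,3R)-3-[(benzyloxy)methyl]-2-Ar-7-methoxy-2,3-dihydro-1-benzofuran-5-yl (2,3-cis).

**Fragment A: the cis-dihydrobenzofuran aldehyde**

Step 1
Reactants: 1 methyl vanillate
Product: 2 methyl 4-hydroxy-3-iodo-5-methoxybenzoate
Conditions: NIS, TFA (cat.), MeCN, rt
Reagents that add atoms: N-iodosuccinimide, O=C1CCC(=O)N1I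
Why: Electrophilic aromatic iodination, directed by the free phenol to its only open ortho position because the para position carries the ester.

Step 2
Reactants: 2 methyl 4-hydroxy-3-iodo-5-methoxybenzoate; 3 4-(benzyloxy)-3-methoxybenzyl chloride
Product: 4 methyl 4-{[4-(benzyloxy)-3-methoxyphenyl]methoxy}-3-iodo-5-methoxybenzoate
Conditions: K2CO3, KI (cat.), DMF, 60 °C
Reagents that add atoms: none
Why: Williamson ether synthesis of the phenoxide with a reactive benzylic chloride; this oxygen and its CH2 become O1 and C2 of the dihydrobenzofuran.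

Step 3
Reactants: 4 methyl 4-{[4-(benzyloxy)-3-methoxyphenyl]methoxy}-3-iodo-5-methoxybenzoate
Product: 5 methyl 4-{[4-(benzyloxy)-3-methoxyphenyl]methoxy}-3-(1-diazo-2-ethoxy-2-oxoethyl)-5-methoxybenzoate
Conditions: ethyl diazoacetate, Pd(PPh3)4 (5 mol%), Et3N, Bu4NBr, MeCN, 45 °C
Reagents that add atoms: ethyl diazoacetate, CCOC(=O)C=[N+]=[N-]
Why: Palladium-catalysed cross-coupling of an aryl iodide with the C–H bond of a diazoacetate (oxidative addition to zerovalent palladium, base-assisted transfer of the diazo carbon, reductive elimination), which keeps the diazo group.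

Step 4
Reactants: 5 the aryldiazoacetate
Product: 6 3-ethyl 5-methyl (2R,3S)-2-Ar-7-methoxy-2,3-dihydro-1-benzofuran-3,5-dicarboxylate (2,3-cis)
Conditions: Rh2(S-PTTL)4 (1 mol%), toluene, −60 °C
Reagents that add atoms: none
Why: Dirhodium-carbenoid intramolecular 1,5 C–H insertion into the benzylic OCH2 group; the concerted insertion gives the kinetic cis-2-aryl-3-ester and the chiral carboxylate ligands choose the enantiotopic C–H bond, setting both ring stereocentres.

Step 5
Reactants: 6 the cis diester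
Product: 7 [(2R,3R)-2-Ar-7-methoxy-2,3-dihydro-1-benzofuran-3,5-diyl]dimethanol
Conditions: LiAlH4, THF, −20 to 0 °C; aq. Rochelle salt
Reagents that add atoms: none
Why: Hydride reduction of both esters, run cold so that the epimerisable cis C3 centre is reduced before base can convert it to trans.

Step 6
Reactants: 7 the diol
Product: 8 (2R,3R)-2-Ar-3-(hydroxymethyl)-7-methoxy-2,3-dihydro-1-benzofuran-5-carbaldehyde
Conditions: activated MnO2, CH2Cl2, rt
Reagents that add atoms: none
Why: MnO2 oxidation is selective for the benzylic alcohol and leaves the aliphatic primary alcohol.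

Step 7
Reactants: 8 the hydroxy aldehyde
Product: 9 (2R,3R)-3-[(benzyloxy)methyl]-2-Ar-7-methoxy-2,3-dihydro-1-benzofuran-5-carbaldehyde (DHB–CHO)
Conditions: BnBr, Ag2O, CH2Cl2, rt
Reagents that add atoms: benzyl bromide, BrCc1ccccc1
Why: Silver-oxide-promoted O-benzylation under neutral conditions, which tolerates the non-enolisable aldehyde and the cis ring.

**Fragment B: the chiral allenylstannane**

Step 8
Reactants: 10 4-(benzyloxy)-3-methoxybenzaldehyde
Product: 11 1-(benzyloxy)-4-ethynyl-2-methoxybenzene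
Conditions: dimethyl (1-diazo-2-oxopropyl)phosphonate, K2CO3, MeOH, rt
Reagents that add atoms: dimethyl (1-diazo-2-oxopropyl)phosphonate, COP(=O)(OC)C(=[N+]=[N-])C(C)=O
Why: Ohira–Bestmann variant of the Seyferth–Gilbert homologation converts the aldehyde into the terminal alkyne.

Step 9
Reactants: 11 1-(benzyloxy)-4-ethynyl-2-methoxybenzene; 12 2-(benzyloxy)-N-methoxy-N-methylacetamide
Product: 14 1-(benzyloxy)-4-Ar-but-3-yn-2-one, via lithium acetylide 13 (not isolated)
Conditions: n-BuLi, THF, −78 °C; then 12, −78 to 0 °C; aq. NH4Cl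
Reagents that add atoms: none
Why: Acylation of a lithium acetylide by a Weinreb amide, whose chelated tetrahedral intermediate prevents a second addition.

Step 10
Reactants: 14 the ynone
Product: 15 (2R)-1-(benzyloxy)-4-Ar-but-3-yn-2-ol
Conditions: Ru[(S,S)-TsDPEN](p-cymene) (1 mol%), iPrOH, rt
Reagents that add atoms: none
Why: Noyori asymmetric transfer hydrogenation of an alkynyl ketone; the catalyst differentiates the alkynyl and CH2OBn sides and sets the carbinol centre.

Step 11
Reactants: 15 the (R)-propargylic alcohol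
Product: 16 (2R)-1-(benzyloxy)-4-Ar-but-3-yn-2-yl methanesulfonate
Conditions: MsCl, Et3N, CH2Cl2, −40 °C
Reagents that add atoms: methanesulfonyl chloride, CS(=O)(=O)Cl
Why: Sulfonylation at oxygen with retention at carbon; the mesylate is used crude.

Step 12
Reactants: 16 the (R)-mesylate
Product: 17 tributyl[(Ra)-4-(benzyloxy)-1-Ar-buta-1,2-dien-1-yl]stannane
Conditions: Bu3SnH, LDA, THF, −78 °C; CuBr·SMe2; then 16, −78 °C
Reagents that add atoms: tributyltin hydride, CCCC[SnH](CCCC)CCCC (delivered as tributylstannyllithium, [Li][Sn](CCCC)(CCCC)CCCC)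
Why: Anti SN2′ displacement of the propargylic mesylate by the stannylcopper reagent (Marshall allenylstannane synthesis) transfers the central chirality of 16 to the allene axis.

**Union and endgame**

Step 13
Reactants: 9 DHB–CHO; 17 the allenylstannane
Product: 18 (1R,2R)-2-[(benzyloxy)methyl]-4-Ar-1-DHB-but-3-yn-1-ol (syn)
Conditions: BF3·OEt2, CH2Cl2, −78 °C; aq. NaHCO3
Reagents that add atoms: none
Why: Marshall BF3-promoted SE2′ addition of an allenylstannane to an aldehyde; attack anti to tin sets C3 from the allene axis and the open transition state should favour the syn alcohol, setting C2.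

Step 14
Reactants: 18 the syn homopropargylic alcohol
Product: 19 {[(1R,2R)-2-[(benzyloxy)methyl]-4-Ar-1-DHB-but-3-yn-1-yl]oxy}acetic acid
Conditions: NaH, BrCH2CO2H, THF/DMF, 0 °C to rt; cold 0.5 M HCl
Reagents that add atoms: bromoacetic acid, OC(=O)CBr
Why: Williamson O-alkylation of the sodium alkoxide with sodium bromoacetate, retaining configuration at C2 and installing the future C5 as the acid CH2.

Step 15
Reactants: 19 the alkoxyacetic acid
Product: 21 (2R,3R)-3-[(benzyloxy)methyl]-4-(Ar-methylidene)-2-DHB-oxolane (E/Z mixture), via N-acyloxyphthalimide 20 (not isolated)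
Conditions: N-hydroxyphthalimide, DIC, DMAP (cat.), CH2Cl2, rt; then Ru(bpy)3(PF6)2 (1 mol%), Hantzsch ester, iPr2NEt, blue LEDs, rt
Reagents that add atoms: none
Why: Single-electron reduction of ester 20 by the photoreduced ruthenium catalyst (Hantzsch ester as terminal reductant) releases phthalimide anion and CO2 and leaves the nucleophilic radical O1–C5H2•, which adds to alkyne carbon C4; the resulting α-aryl vinyl radical takes a hydrogen atom from the Hantzsch ester. The closest known reaction types are the tin hydride cyclisation of alkoxymethyl radicals to oxolanes and the photoreductive decarboxylative radical addition of N-acyloxyphthalimides. The oxolane closes in the 5-exo-dig mode; 6-endo attack at the aryl-bearing carbon is stereoelectronically worse and would forfeit the aryl-stabilised vinyl radical. No stereocentre is created (C4 becomes sp2) and C2 and C3 are untouched. The step needs ring closure to beat hydrogen transfer to the open radical and β-scission of the benzylic C2–O bond, which the aryl-activated alkyne, the slow hydrogen donor and room temperature should secure.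

Step 16
Reactants: 21 the benzylidene oxolane
Product: 22 (3S,6R,7R)-7-[(benzyloxy)methyl]-2-Ar-6-DHB-1,5-dioxaspiro[2.4]heptane
Conditions: DMDO, acetone, −20 to 0 °C
Reagents that add atoms: dimethyldioxirane, CC1(C)OO1
Why: Neutral dioxirane epoxidation of the electron-rich alkene from the face opposite the cis C2 aryl and C3 CH2OBn groups, placing the C4 oxygen trans to both.

Step 17
Reactants: 22 the spiro epoxide
Product: 23 the target (CNP0284796.1)
Conditions: H2 (1 atm), 10% Pd/C, NaHCO3, EtOAc/EtOH, rt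
Reagents that add atoms: none
Why: Catalytic hydrogenolysis cleaves the benzylic epoxide C–O bond (C4–O kept with retention, giving the tertiary alcohol and the benzyl CH2) and removes the four benzyl ethers.

**Compound list**

1 | methyl vanillate (methyl 4-hydroxy-3-methoxybenzoate) | COC(=O)c1ccc(O)c(OC)c1 | starting material
2 | methyl 4-hydroxy-3-iodo-5-methoxybenzoate | COC(=O)c1cc(I)c(O)c(OC)c1 | intermediate
3 | 4-(benzyloxy)-3-methoxybenzyl chloride | ClCc1ccc(OCc2ccccc2)c(OC)c1 | starting material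
4 | methyl 4-{[4-(benzyloxy)-3-methoxyphenyl]methoxy}-3-iodo-5-methoxybenzoate | COC(=O)c1cc(I)c(OCc2ccc(OCc3ccccc3)c(OC)c2)c(OC)c1 | intermediate
5 | methyl 4-{[4-(benzyloxy)-3-methoxyphenyl]methoxy}-3-(1-diazo-2-ethoxy-2-oxoethyl)-5-methoxybenzoate | CCOC(=O)C(=[N+]=[N-])c1cc(C(=O)OC)cc(OC)c1OCc1ccc(OCc2ccccc2)c(OC)c1 | intermediate
6 | 3-ethyl 5-methyl (2R,3S)-2-[4-(benzyloxy)-3-methoxyphenyl]-7-methoxy-2,3-dihydro-1-benzofuran-3,5-dicarboxylate (cis) | COC(=O)c1cc(OC)c2c(c1)[C@H](C(=O)OCC)[C@H](c1ccc(OCc3ccccc3)c(OC)c1)O2 | intermediate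
7 | [(2R,3R)-2-[4-(benzyloxy)-3-methoxyphenyl]-7-methoxy-2,3-dihydro-1-benzofuran-3,5-diyl]dimethanol (cis) | OCc1cc(OC)c2c(c1)[C@H](CO)[C@H](c1ccc(OCc3ccccc3)c(OC)c1)O2 | intermediate
8 | (2R,3R)-2-[4-(benzyloxy)-3-methoxyphenyl]-3-(hydroxymethyl)-7-methoxy-2,3-dihydro-1-benzofuran-5-carbaldehyde | O=Cc1cc(OC)c2c(c1)[C@H](CO)[C@H](c1ccc(OCc3ccccc3)c(OC)c1)O2 | intermediate
9 | (2R,3R)-3-[(benzyloxy)methyl]-2-[4-(benzyloxy)-3-methoxyphenyl]-7-methoxy-2,3-dihydro-1-benzofuran-5-carbaldehyde | O=Cc1cc(OC)c2c(c1)[C@H](COCc1ccccc1)[C@H](c1ccc(OCc3ccccc3)c(OC)c1)O2 | intermediate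
10 | 4-(benzyloxy)-3-methoxybenzaldehyde | O=Cc1ccc(OCc2ccccc2)c(OC)c1 | starting material
11 | 1-(benzyloxy)-4-ethynyl-2-methoxybenzene | C#Cc1ccc(OCc2ccccc2)c(OC)c1 | intermediate
12 | 2-(benzyloxy)-N-methoxy-N-methylacetamide | CON(C)C(=O)COCc1ccccc1 | starting material
13 | lithium [4-(benzyloxy)-3-methoxyphenyl]acetylide | [Li]C#Cc1ccc(OCc2ccccc2)c(OC)c1 | intermediate
14 | 1-(benzyloxy)-4-[4-(benzyloxy)-3-methoxyphenyl]but-3-yn-2-one | O=C(COCc1ccccc1)C#Cc1ccc(OCc2ccccc2)c(OC)c1 | intermediate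
15 | (2R)-1-(benzyloxy)-4-[4-(benzyloxy)-3-methoxyphenyl]but-3-yn-2-ol | O[C@H](C#Cc1ccc(OCc2ccccc2)c(OC)c1)COCc1ccccc1 | intermediate
16 | (2R)-1-(benzyloxy)-4-[4-(benzyloxy)-3-methoxyphenyl]but-3-yn-2-yl methanesulfonate | CS(=O)(=O)O[C@H](C#Cc1ccc(OCc2ccccc2)c(OC)c1)COCc1ccccc1 | intermediate
17 | tributyl{(Ra)-4-(benzyloxy)-1-[4-(benzyloxy)-3-methoxyphenyl]buta-1,2-dien-1-yl}stannane | CCCC[Sn](CCCC)(CCCC)C(c1ccc(OCc2ccccc2)c(OC)c1)=[C@]=C([H])COCc1ccccc1 | intermediate
18 | (1R,2R)-2-[(benzyloxy)methyl]-4-[4-(benzyloxy)-3-methoxyphenyl]-1-{(2R,3R)-3-[(benzyloxy)methyl]-2-[4-(benzyloxy)-3-methoxyphenyl]-7-methoxy-2,3-dihydro-1-benzofuran-5-yl}but-3-yn-1-ol | O[C@@H](c1cc(OC)c2c(c1)[C@H](COCc1ccccc1)[C@H](c1ccc(OCc3ccccc3)c(OC)c1)O2)[C@H](C#Cc1ccc(OCc2ccccc2)c(OC)c1)COCc1ccccc1 | intermediate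
19 | 2-{[(1R,2R)-2-[(benzyloxy)methyl]-4-[4-(benzyloxy)-3-methoxyphenyl]-1-(DHB)but-3-yn-1-yl]oxy}acetic acid | OC(=O)CO[C@@H](c1cc(OC)c2c(c1)[C@H](COCc1ccccc1)[C@H](c1ccc(OCc3ccccc3)c(OC)c1)O2)[C@H](C#Cc1ccc(OCc2ccccc2)c(OC)c1)COCc1ccccc1 | intermediate
20 | 1,3-dioxoisoindolin-2-yl ester of acid 19 | O=C1c2ccccc2C(=O)N1OC(=O)CO[C@@H](c1cc(OC)c2c(c1)[C@H](COCc1ccccc1)[C@H](c1ccc(OCc3ccccc3)c(OC)c1)O2)[C@H](C#Cc1ccc(OCc2ccccc2)c(OC)c1)COCc1ccccc1 | intermediate
21 | (2R,3R)-3-[(benzyloxy)methyl]-4-{[4-(benzyloxy)-3-methoxyphenyl]methylidene}-2-(DHB)oxolane, E/Z mixture | COc1cc(C=C2CO[C@@H](c3cc(OC)c4c(c3)[C@H](COCc3ccccc3)[C@H](c3ccc(OCc5ccccc5)c(OC)c3)O4)[C@H]2COCc2ccccc2)ccc1OCc1ccccc1 | intermediate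
22 | (3S,6R,7R)-7-[(benzyloxy)methyl]-2-[4-(benzyloxy)-3-methoxyphenyl]-6-(DHB)-1,5-dioxaspiro[2.4]heptane, C2 epimers | COc1cc(C2O[C@@]23CO[C@@H](c4cc(OC)c5c(c4)[C@H](COCc4ccccc4)[C@H](c4ccc(OCc6ccccc6)c(OC)c4)O5)[C@H]3COCc2ccccc2)ccc1OCc1ccccc1 | intermediate
23 | (3S,4R,5R)-5-[(2R,3R)-2-(4-hydroxy-3-methoxyphenyl)-3-(hydroxymethyl)-7-methoxy-2,3-dihydro-1-benzofuran-5-yl]-3-[(4-hydroxy-3-methoxyphenyl)methyl]-4-(hydroxymethyl)oxolan-3-ol | COc1cc(C[C@@]2(O)CO[C@@H](c3cc(OC)c4c(c3)[C@H](CO)[C@H](c3ccc(O)c(OC)c3)O4)[C@H]2CO)ccc1O | target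

**Totals.** Total step count: 17. Longest linear sequence: 12 steps (steps 1–7 and 13–17).

**Steps most likely to fail**

1. Step 13. The open transition state may discriminate syn from anti only weakly with an aromatic aldehyde, eroding control at C2, and BF3 may ionise the benzylic C–O bonds. Fallback (sets out from 9, returns at 18): an auxiliary-controlled aldol replaces the allenylmetal addition. 3-(Benzyloxy)propanoic acid and (R)-4-benzyloxazolidin-2-one (pivaloyl chloride, Et3N, LiCl, THF) give the imide (R)-4-benzyl-3-[3-(benzyloxy)propanoyl]oxazolidin-2-one F1. Its Z-boron enolate (Bu2BOTf, iPr2NEt, CH2Cl2, −78 °C) adds to 9 in an Evans syn aldol reaction to give the (2R,3R) aldol adduct F2, with both new centres as in 18. TESOTf and 2,6-lutidine give the triethylsilyl ether F3. LiBH4 (THF, MeOH) cleaves the auxiliary to the primary alcohol F4. Dess–Martin periodinane gives the aldehyde F5. Ohira–Bestmann homologation (K2CO3, MeOH) gives the terminal alkyne F6. Sonogashira coupling with 1-(benzyloxy)-4-iodo-2-methoxybenzene (PdCl2(PPh3)2, CuI, Et3N) gives the silylated arylalkyne F7. TBAF in THF removes the silyl group and returns 18.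

2. Step 15. Hydrogen-atom transfer may reach the alkoxymethyl radical before ring closure, or the activated ester may hydrolyse before electron transfer. Fallback (sets out from 18, returns at 21): a thermal tin hydride chain from a selenide replaces photoreductive decarboxylation. The sodium alkoxide of 18 (NaH, THF) is alkylated with chloromethyl phenyl selenide to give the (phenylselanyl)methyl ether F8. Slow addition of Bu3SnH with Et3B and air in toluene at 0 °C abstracts the phenylselanyl group, and the same 5-exo-dig closure gives 21.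

3. Step 17. Palladium may isomerise the aryl epoxide to carbonyl compounds before C–O hydrogenolysis, and the benzylic C–O bonds of the two cyclic ethers may be over-reduced while the alkyl benzyl ethers are still being cleaved. Fallback (sets out from 22, returns at 23): LiEt3BH in THF at 0 °C opens the epoxide by hydride attack at the less hindered benzylic carbon to give the tetra-O-benzyl tertiary alcohol F9. The benzyl ethers are then removed by transfer hydrogenolysis (Pd(OH)2 on carbon, 1,4-cyclohexadiene, EtOH), which can be stopped before the ring C–O bonds react.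

**Further compounds**

F1 | step 13 | (R)-4-benzyl-3-[3-(benzyloxy)propanoyl]oxazolidin-2-one | O=C(CCOCc1ccccc1)N1[C@H](Cc2ccccc2)COC1=O
F2 | step 13 | (R)-4-benzyl-3-[(2R,3R)-2-[(benzyloxy)methyl]-3-hydroxy-3-(DHB)propanoyl]oxazolidin-2-one | O=C(N1[C@H](Cc2ccccc2)COC1=O)[C@H](COCc1ccccc1)[C@@H](O)c1cc(OC)c2c(c1)[C@H](COCc1ccccc1)[C@H](c1ccc(OCc3ccccc3)c(OC)c1)O2
F3 | step 13 | triethylsilyl ether of F2 | O=C(N1[C@H](Cc2ccccc2)COC1=O)[C@H](COCc1ccccc1)[C@@H](O[Si](CC)(CC)CC)c1cc(OC)c2c(c1)[C@H](COCc1ccccc1)[C@H](c1ccc(OCc3ccccc3)c(OC)c1)O2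
F4 | step 13 | 2-[(benzyloxy)methyl]-3-(DHB)-3-(triethylsilyloxy)propan-1-ol | OC[C@H](COCc1ccccc1)[C@@H](O[Si](CC)(CC)CC)c1cc(OC)c2c(c1)[C@H](COCc1ccccc1)[C@H](c1ccc(OCc3ccccc3)c(OC)c1)O2
F5 | step 13 | 2-[(benzyloxy)methyl]-3-(DHB)-3-(triethylsilyloxy)propanal | O=C[C@H](COCc1ccccc1)[C@@H](O[Si](CC)(CC)CC)c1cc(OC)c2c(c1)[C@H](COCc1ccccc1)[C@H](c1ccc(OCc3ccccc3)c(OC)c1)O2
F6 | step 13 | triethylsilyl ether of 2-[(benzyloxy)methyl]-1-(DHB)but-3-yn-1-ol | C#C[C@H](COCc1ccccc1)[C@@H](O[Si](CC)(CC)CC)c1cc(OC)c2c(c1)[C@H](COCc1ccccc1)[C@H](c1ccc(OCc3ccccc3)c(OC)c1)O2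
F7 | step 13 | triethylsilyl ether of 18 | COc1cc(C#C[C@H](COCc2ccccc2)[C@@H](O[Si](CC)(CC)CC)c2cc(OC)c3c(c2)[C@H](COCc2ccccc2)[C@H](c2ccc(OCc4ccccc4)c(OC)c2)O3)ccc1OCc1ccccc1
F8 | step 15 | (phenylselanyl)methyl ether of 18 | C(O[C@@H](c1cc(OC)c2c(c1)[C@H](COCc1ccccc1)[C@H](c1ccc(OCc3ccccc3)c(OC)c1)O2)[C@H](C#Cc1ccc(OCc2ccccc2)c(OC)c1)COCc1ccccc1)[Se]c1ccccc1
F9 | step 17 | tetra-O-benzyl ether of 23 | COc1cc(C[C@@]2(O)CO[C@@H](c3cc(OC)c4c(c3)[C@H](COCc3ccccc3)[C@H](c3ccc(OCc5ccccc5)c(OC)c3)O4)[C@H]2COCc2ccccc2)ccc1OCc1ccccc1
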